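Reciprocal minutes are the unit to look for: a flask that makes target while target turns into isomer of the product runs on a clock of that unit.

| flask | starting material | coupling partner | free catalyst | remark | time |
|---|---|---|---|---|---|
| Thursday's | 0.092 M | 1.5 equiv | 0.054 mol% | run made earlier |  |
| Friday's | 0.092 M | 2.1 equiv | 0.054 mol% | run made earlier |  |
| Monday's | 0.092 M | 3.3 equiv | 0.054 mol% | run made earlier |  |
| Sunday's | 0.092 M | 1.5 equiv | 0.027 mol% | run made earlier |  |
| blue | 0.092 M | 1.50 equiv | 0.054 mol% | everything together in a closed stirred flask, run for 12 min | 12 min |
| red | 0.092 M | 1.50 equiv | 0.054 mol% | a tube with plug flow, the mixed feed as stated, residence time 12 min | 12 min |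
| amber | 0.092 M (fed, over 9.60 min) | 1.50 equiv | 0.054 mol% | a stirred flask in which starting material is dosed at a steady rate over 9.60 min without added volume, worked up at 12 min | 12 min |
| green | 0.092 M | 1.50 equiv | 0.054 mol% | one stirred flow tank at steady state, fed with the mixture as stated, mean residence time 12 min |  |

1. the set-up with the highest share of target in all that became target or isomer of the product, at the outlet or at the end ("none" if the first two lie within 2 percentage points) (blue / red / amber / green / none)
2. share of target in all that became target or isomer of the product, at the outlet or at the end, blue
3. share of target in all that became target or isomer of the product, at the outlet or at the end, red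
4. share of target in all that became target or isomer of the product, at the outlet or at the end, amber
5. share of target in all that became target or isomer of the product, at the outlet or at the end, green

- the stated concentrations are those of everything mixed, before any reaction; amounts are the same in each set-up
- the feed brings no volume worth counting
- the earlier runs were made in a closed, stirred flask

| run | time / min | target / % | isomer of the product / % |
|---|---|---|---|
| Thursday's | 2.00 | 2.7 | 0.6 |
| Thursday's | 4.00 | 4.5 | 0 |
| Thursday's | 5.00 | 5.5 | 0.3 |
| Thursday's | 8.00 | 8.0 | 2.5 |
| Friday's | 2.50 | 2.6 | 0 |
| Friday's | 5.00 | 5.3 | 1.4 |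
| Friday's | 8.00 | 8.9 | 2.3 |
| Friday's | 10.0 | 9.4 | 3.0 |
| Monday's | 2.50 | 2.9 | 0 |
| Monday's | 5.00 | 6.7 | 1.7 |
| Monday's | 8.00 | 8.9 | 2.4 |
| Monday's | 10.0 | 9.9 | 4.2 |
| Sunday's | 2.50 | 1.5 | 0.2 |
| Sunday's | 5.00 | 3.0 | 0.2 |
| Sunday's | 8.00 | 4.1 | 0.8 |
| Sunday's | 10.0 | 4.5 | 1.9 |

(each reading ± 0.5 percentage points)

Read the rows at 8.00 min. Thursday, with 1.5 equiv of coupling partner, gives 8.0% target and Monday, with 3.3 equiv, gives 8.9%, so more coupling partner changes little, but Sunday, at Thursday's coupling partner and half of its catalyst, gives about half of Thursday's target. The isomer column starts near zero and climbs late, so we take it to come from target. At 10.0 min, isomer over target reads 0.319 on Friday, 0.424 on Monday and 0.422 on Sunday, where the scatter is about 0.111. So within that scatter this ratio shows no sign of following the catalyst.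

Now solve both ends, with target made steadily and x standing for k times the time. For small x the share of target (the selectivity) is 1 − x/2, the mean age being half the time. For large x it is 1/x. The curve (​1 − e^(−x))/x joins them, and it makes isomer over target about x/2 + x·x/12. The Friday, Monday and Sunday readings at 10.0 min, pooled, give a ratio of 0.382, so x reads 0.686 and k reads 0.0686 min⁻¹, the ageing rate, the fraction of target lost to isomer each minute.

Our reckoning follows. Blue and red share one history, giving 68.1%. Green's target has a mean age of 12 min, twice blue's, and 1/(1 + kτ) gives 54.8%. If amber's rate follows the starting material dosed, its mean age is 4.13 min. Using twice that age as the time gives 76.3%, higher than blue.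

The forecast names amber, with blue 69%, red 69%, amber 76% and green 56%, a little above ours on blue and green. Its amber rests on this: “Amber makes product later if the rate follows starting material”.

The flask gives amber: blue 71.7%, red 71.7%, amber 75.4%, green 60.1%.

    catalyst intermediate D → free catalyst + target (k = 192 min⁻¹)
    starting material + catalyst intermediate B ⇌ catalyst intermediate C (K = 18.0 M⁻¹, k = 2500 M⁻¹ min⁻¹)
    target ⇌ isomer of the product (K = 23.0, k = 0.0569 min⁻¹)
    catalyst intermediate A → catalyst intermediate B (k = 58.2 min⁻¹)
    catalyst intermediate C ⇌ released group + catalyst intermediate D (K = 0.0106 M, k = 225 min⁻¹)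
    coupling partner + free catalyst → catalyst intermediate A (k = 1370 M⁻¹ min⁻¹)
    released group → by-product carried off (k = 0.0155 min⁻¹)

In amber, free catalyst has a half-life of 0.23 s at 6.83 min by its step to catalyst intermediate A, while target and isomer relax by their own step, both ways together, with a half-life of 11.7 min, far slower and close to the run's 12 min. Amber's catalyst intermediate A moves from 36.9% to 35.2% between 9.60 min and 12.0 min, while amber's isomer moves from 1.80% to 2.89%.

Read amber at 30 min instead: the mean age becomes 12.8 min, and k on twice that age gives a share of 47.2%. The computed flask holds 14.1% target and 15.0% isomer, a share of 48.4%.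

Readings and results are simulated on assumed constants; noise was put on by code.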